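**Retrosynthetic overview**

- The target is the C15 (Z)-p-coumarate of labd-7-ene-2α,15-diol. The ester is made last, by Still–Gennari olefination of a C15 phosphonoacetate with silyl-protected 4-hydroxybenzaldehyde.
- The strategy rests on ring B: a cyclohexene whose C9–C10 bond joins the quaternary C10 (C20 methyl) to C9, with H9 anti to C20. That bond is cut by a retro-6π photochemical (conrotatory) electrocyclisation, which opens the labda-5,7-diene to the (6Z,8E)-9,10-seco triene C10=C5–C6=C7–C8=C9.
- The triene comes from a dienyne (Sonogashira coupling, then Lindlar reduction). The ring A enol triflate is made from ketoisophorone; the C6–C9/C11–C15 enyne is made from (S)-citronellol by ozonolysis, Wittig olefination and alkyne homologation.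
- Ring order: ring A is carried in from the chiral pool with C2 set; ring B is closed in the key step, which sets C9 and C10; C5 is set afterwards by α-face hydrogenation of C5–C6.

Key step: step 11

Remark: labdane numbering (C1–C20) is used for every intermediate, α and β mean the faces of the final decalin, and the Wittig ylide, the diazophosphonate, the phosphonoacetic acid and the silylated aldehyde are taken as purchased reagents.

**Step 1**
Reactants: 1 ketoisophorone (2,6,6-trimethylcyclohex-2-ene-1,4-dione)
Product: 2 (6R)-2,2,6-trimethylcyclohexane-1,4-dione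
Conditions: ene-reductase OYE2 (old yellow enzyme), NADP+ (cat.), glucose dehydrogenase, D-glucose, phosphate buffer pH 7, MTBE overlay, 30 °C
Reagents that add atoms: none
Why: Flavin-dependent ene-reductases add hydride and a proton trans across the activated ring alkene (enzymatic asymmetric conjugate reduction), and this enzyme family is known to give the (6R)-dione, so the methyl-bearing centre is set by the enzyme.

**Step 2**
Reactants: 2 (6R)-2,2,6-trimethylcyclohexane-1,4-dione
Product: 3 (4R,6R)-4-hydroxy-2,2,6-trimethylcyclohexan-1-one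
Conditions: H2 (5 bar), Raney Ni, MeOH, 25 °C; crystallisation
Reagents that add atoms: none
Why: Heterogeneous ketone hydrogenation should reduce only the open C4 carbonyl (C1 is flanked by three methyl groups) and deliver hydrogen to the face away from the axial C2 methyl, giving the 4,6-trans alcohol with 4R; the minor cis isomer is removed by crystallisation.

**Step 3**
Reactants: 3 (4R,6R)-4-hydroxy-2,2,6-trimethylcyclohexan-1-one
Product: 4 (4R,6R)-4-[(tert-butyldimethylsilyl)oxy]-2,2,6-trimethylcyclohexan-1-one
Conditions: TBSCl, imidazole, DMF, 25 °C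
Reagents that add atoms: TBSCl (tert-butyldimethylsilyl chloride), CC(C)(C)[Si](C)(C)Cl
Why: Standard silylation of a secondary alcohol, which leaves the hindered ketone and both stereocentres alone.

**Step 4**
Reactants: 4 (4R,6R)-4-[(tert-butyldimethylsilyl)oxy]-2,2,6-trimethylcyclohexan-1-one
Product: 6 (4R)-4-[(tert-butyldimethylsilyl)oxy]-2,6,6-trimethylcyclohex-1-en-1-yl trifluoromethanesulfonate, via lithium enolate 5 (not isolated)
Conditions: LDA, THF, −78 °C; PhNTf2, −78 → 0 °C
Reagents that add atoms: PhNTf2 (N-phenylbis(trifluoromethanesulfonimide)), O=S(=O)(N(c1ccccc1)S(=O)(=O)C(F)(F)F)C(F)(F)F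
Why: C6 carries the only α-hydrogen, so deprotonation gives the single enolate 5, which is trapped on oxygen (enol triflate formation); the C6 centre is erased on purpose and the silyloxy-bearing carbon is untouched.

**Step 5**
Reactants: 7 (S)-citronellol
Product: 8 tert-butyl{[(3S)-3,7-dimethyloct-6-en-1-yl]oxy}dimethylsilane
Conditions: TBSCl, imidazole, CH2Cl2, 0 → 25 °C
Reagents that add atoms: TBSCl (tert-butyldimethylsilyl chloride), CC(C)(C)[Si](C)(C)Cl
Why: Standard silylation of a primary alcohol.

**Step 6**
Reactants: 8 tert-butyl{[(3S)-3,7-dimethyloct-6-en-1-yl]oxy}dimethylsilane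
Product: 10 (4S)-6-[(tert-butyldimethylsilyl)oxy]-4-methylhexanal, via secondary ozonide 9 (not isolated)
Conditions: O3, CH2Cl2, −78 °C; PPh3, −78 → 25 °C
Reagents that add atoms: ozone, [O-][O+]=O
Why: Ozonolysis with reductive work-up cleaves the trisubstituted alkene to the aldehyde (future C9) and does not touch the remote methyl-bearing centre (future C13) or the silyl ether.

**Step 7**
Reactants: 10 (4S)-6-[(tert-butyldimethylsilyl)oxy]-4-methylhexanal; 11 2-(triphenylphosphoranylidene)propanal
Product: 12 (2E,6S)-8-[(tert-butyldimethylsilyl)oxy]-2,6-dimethyloct-2-enal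
Conditions: toluene, 90 °C
Reagents that add atoms: none
Why: Wittig olefination with the stabilised α-methyl ylide gives the (E)-2-methyl enal, which fixes the later 8E geometry (C7 trans to C11).

**Step 8**
Reactants: 12 (2E,6S)-8-[(tert-butyldimethylsilyl)oxy]-2,6-dimethyloct-2-enal; 13 dimethyl (1-diazo-2-oxopropyl)phosphonate
Product: 14 tert-butyl{[(3S,6E)-3,7-dimethylnon-6-en-8-yn-1-yl]oxy}dimethylsilane
Conditions: K2CO3, MeOH, 0 → 20 °C
Reagents that add atoms: none
Why: Seyferth–Gilbert homologation in the Ohira–Bestmann variant converts the aldehyde into the terminal alkyne through a diazoalkene and 1,2-hydrogen shift; the α-methyl, β-alkyl substitution of the enal should suppress the conjugate addition of methanol that troubles unhindered enals, and the alkene geometry is not involved.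

**Step 9**
Reactants: 6 (4R)-4-[(tert-butyldimethylsilyl)oxy]-2,6,6-trimethylcyclohex-1-en-1-yl trifluoromethanesulfonate; 14 tert-butyl{[(3S,6E)-3,7-dimethylnon-6-en-8-yn-1-yl]oxy}dimethylsilane
Product: 15 (2R,8E,13S)-2,15-bis[(tert-butyldimethylsilyl)oxy]-9,10-secolabda-5(10),8-dien-6-yne (ring A cyclohexene joined at C5 through C6≡C7 to the C8-methyl alkene)
Conditions: PdCl2(PPh3)2 (5 mol %), CuI (10 mol %), Et3N, DMF, 25 °C, degassed
Reagents that add atoms: none
Why: Sonogashira coupling of a cyclohexenyl triflate with a terminal enyne is the established dienyne entry to previtamin-type trienes, and 2,6,6-trimethylcyclohexenyl triflates are known partners despite their hindrance.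

**Step 10**
Reactants: 15 (2R,8E,13S)-2,15-bis[(tert-butyldimethylsilyl)oxy]-9,10-secolabda-5(10),8-dien-6-yne
Product: 16 (2R,6Z,8E,13S)-2,15-bis[(tert-butyldimethylsilyl)oxy]-9,10-secolabda-5(10),6,8-triene
Conditions: H2 (1 atm), Pd/CaCO3 poisoned with Pb(OAc)2 (Lindlar catalyst), quinoline, hexane, 0 °C, dark; filtered cold and used at once
Reagents that add atoms: none
Why: Lindlar semi-hydrogenation adds H2 syn to the alkyne to give the 6Z alkene, as in the preparation of previtamin D trienes from their dienynes, and working at 0 °C keeps the [1,7]-hydrogen shifts from C20 or C11 slow.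

**Step 11**
Reactants: 16 (2R,6Z,8E,13S)-2,15-bis[(tert-butyldimethylsilyl)oxy]-9,10-secolabda-5(10),6,8-triene
Product: 17 (2S,9S,10R,13S)-2,15-bis[(tert-butyldimethylsilyl)oxy]labda-5,7-diene (2α-silyloxy, 9α-H, 10β-methyl)
Conditions: hν (310 nm LEDs or Hg lamp with a filter cutting off below 300 nm), degassed MTBE, −40 °C, Ar
Reagents that add atoms: none
Why: Excitation of the s-cis,Z,s-cis conformer of 16 leads to a conrotatory 6π electrocyclisation, the excited-state allowed mode, which joins the triene termini C9 and C10 and closes ring B as a six-membered cyclohexa-1,3-diene. The closest known reaction is the photochemical closure of previtamin D trienes to the 9,10-anti dienes provitamin D and lumisterol. Conrotation turns the two inward groups, the C20 methyl on C10 and H9 (inward because C8=C9 is E), to opposite faces, so the anti relation of C20 and H9 at the new centres C9 and C10 follows from orbital symmetry. The face of C10 that is attacked is decided by the helicity of the triene: with the C2 silyloxy group equatorial, the ring A half-chair places the axial C4 methyl on the β face, H6 leans toward it and away from the nearer equatorial methyl, and C7 to C9 coil under the α face, so C9 should bond to C10 from the α face and leave C20 β, trans to the C2 oxygen. Light above 300 nm is absorbed by the trienes but hardly by the product diene, so closure should outrun reopening and the 6E triene formed by competing isomerisation is pumped back to 16, while −40 °C blocks the thermal [1,7]-hydrogen shift and the thermal disrotatory closure to the syn isomer. The step needs this facial selectivity, which rests only on the conformational bias of ring A; the 9β,10α isomer is removed by chromatography.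

**Step 12**
Reactants: 17 (2S,9S,10R,13S)-2,15-bis[(tert-butyldimethylsilyl)oxy]labda-5,7-diene
Product: 18 (2S,5S,9S,10S,13S)-2,15-bis[(tert-butyldimethylsilyl)oxy]labd-7-ene
Conditions: H2 (1 atm, one equivalent taken up), Raney Ni (W-2), EtOAc, 20 °C
Reagents that add atoms: none
Why: Heterogeneous hydrogenation of homoannular 5,7-dienes, as with steroidal 7-dehydro sterols over Raney Ni, adds one equivalent of H2 across C5–C6 from the α face, opposite C19, C20 and the C9 side chain, which sets the 5α-H of the trans-decalin; saturating C5–C6 also relieves the allylic strain between the equatorial C4 methyl and H6, and the remaining trisubstituted 7-ene is slow to reduce.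

**Step 13**
Reactants: 18 (2S,5S,9S,10S,13S)-2,15-bis[(tert-butyldimethylsilyl)oxy]labd-7-ene
Product: 19 (2S,5S,9S,10S,13S)-2-[(tert-butyldimethylsilyl)oxy]labd-7-en-15-ol
Conditions: CSA (0.2 equiv), MeOH/CH2Cl2 1:1, 0 °C
Reagents that add atoms: none
Why: Acid-catalysed methanolysis cleaves a primary TBS ether much faster than a secondary one (selective desilylation), so only the C15 hydroxyl is freed.

**Step 14**
Reactants: 19 (2S,5S,9S,10S,13S)-2-[(tert-butyldimethylsilyl)oxy]labd-7-en-15-ol; 20 [bis(2,2,2-trifluoroethoxy)phosphoryl]acetic acid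
Product: 21 (2S,5S,9S,10S,13S)-2-[(tert-butyldimethylsilyl)oxy]labd-7-en-15-yl 2-[bis(2,2,2-trifluoroethoxy)phosphoryl]acetate
Conditions: DCC, DMAP (cat.), CH2Cl2, 0 → 20 °C
Reagents that add atoms: none
Why: Steglich carbodiimide esterification of the only free (primary) alcohol with the phosphonoacetic acid.

**Step 15**
Reactants: 21 (2S,5S,9S,10S,13S)-2-[(tert-butyldimethylsilyl)oxy]labd-7-en-15-yl 2-[bis(2,2,2-trifluoroethoxy)phosphoryl]acetate; 22 4-[(tert-butyldimethylsilyl)oxy]benzaldehyde
Product: 24 (2S,5S,9S,10S,13S)-2-[(tert-butyldimethylsilyl)oxy]labd-7-en-15-yl (2Z)-3-{4-[(tert-butyldimethylsilyl)oxy]phenyl}prop-2-enoate, via potassium phosphonate anion 23 (not isolated)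
Conditions: KHMDS, 18-crown-6, THF, −78 °C; then 22, −78 °C, dark
Reagents that add atoms: none
Why: Still–Gennari olefination, in which the trifluoroethyl phosphonate anion 23 adds to the aryl aldehyde and the electron-poor adduct collapses faster than it equilibrates, gives the (Z)-cinnamate under kinetic control.

**Step 16**
Reactants: 24 (2S,5S,9S,10S,13S)-2-[(tert-butyldimethylsilyl)oxy]labd-7-en-15-yl (2Z)-3-{4-[(tert-butyldimethylsilyl)oxy]phenyl}prop-2-enoate
Product: 25 (2S,5S,9S,10S,13S)-2-hydroxylabd-7-en-15-yl (2Z)-3-(4-hydroxyphenyl)prop-2-enoate (CNP0301213.1)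
Conditions: TBAF, AcOH (1:1), THF, 0 → 20 °C, dark
Reagents that add atoms: none
Why: Fluoride cleaves both the aryl and the secondary alkyl silyl ether (desilylation), the acetic acid buffer keeps the phenol protonated so that the ester and the Z alkene are left alone, and light is excluded to prevent Z to E isomerisation.

**Compound list**

1 | ketoisophorone (2,6,6-trimethylcyclohex-2-ene-1,4-dione) | CC1=CC(=O)CC(C)(C)C1=O | starting material
2 | (6R)-2,2,6-trimethylcyclohexane-1,4-dione | C[C@@H]1CC(=O)CC(C)(C)C1=O | intermediate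
3 | (4R,6R)-4-hydroxy-2,2,6-trimethylcyclohexan-1-one | C[C@@H]1C[C@@H](O)CC(C)(C)C1=O | intermediate
4 | (4R,6R)-4-[(tert-butyldimethylsilyl)oxy]-2,2,6-trimethylcyclohexan-1-one | C[C@@H]1C[C@@H](O[Si](C)(C)C(C)(C)C)CC(C)(C)C1=O | intermediate
5 | lithium (4R)-4-[(tert-butyldimethylsilyl)oxy]-2,6,6-trimethylcyclohex-1-en-1-olate | [Li+].CC1=C([O-])C(C)(C)C[C@H](O[Si](C)(C)C(C)(C)C)C1 | intermediate
6 | (4R)-4-[(tert-butyldimethylsilyl)oxy]-2,6,6-trimethylcyclohex-1-en-1-yl trifluoromethanesulfonate | CC1=C(OS(=O)(=O)C(F)(F)F)C(C)(C)C[C@H](O[Si](C)(C)C(C)(C)C)C1 | intermediate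
7 | (S)-citronellol | CC(C)=CCC[C@H](C)CCO | starting material
8 | tert-butyl{[(3S)-3,7-dimethyloct-6-en-1-yl]oxy}dimethylsilane | CC(C)=CCC[C@H](C)CCO[Si](C)(C)C(C)(C)C | intermediate
9 | 3-{(3S)-5-[(tert-butyldimethylsilyl)oxy]-3-methylpentyl}-5,5-dimethyl-1,2,4-trioxolane (secondary ozonide, both epimers at the ring carbon) | CC1(C)OOC(CC[C@H](C)CCO[Si](C)(C)C(C)(C)C)O1 | intermediate
10 | (4S)-6-[(tert-butyldimethylsilyl)oxy]-4-methylhexanal | O=CCC[C@H](C)CCO[Si](C)(C)C(C)(C)C | intermediate
11 | 2-(triphenylphosphoranylidene)propanal | CC(C=O)=P(c1ccccc1)(c1ccccc1)c1ccccc1 | starting material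
12 | (2E,6S)-8-[(tert-butyldimethylsilyl)oxy]-2,6-dimethyloct-2-enal | O=C/C(C)=C/CC[C@H](C)CCO[Si](C)(C)C(C)(C)C | intermediate
13 | dimethyl (1-diazo-2-oxopropyl)phosphonate | COP(=O)(OC)C(=[N+]=[N-])C(C)=O | starting material
14 | tert-butyl{[(3S,6E)-3,7-dimethylnon-6-en-8-yn-1-yl]oxy}dimethylsilane | C#C/C(C)=C/CC[C@H](C)CCO[Si](C)(C)C(C)(C)C | intermediate
15 | (2R,8E,13S)-2,15-bis[(tert-butyldimethylsilyl)oxy]-9,10-secolabda-5(10),8-dien-6-yne | CC1=C(C#C/C(C)=C/CC[C@H](C)CCO[Si](C)(C)C(C)(C)C)C(C)(C)C[C@H](O[Si](C)(C)C(C)(C)C)C1 | intermediate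
16 | (2R,6Z,8E,13S)-2,15-bis[(tert-butyldimethylsilyl)oxy]-9,10-secolabda-5(10),6,8-triene | CC1=C(/C=C\C(C)=C\CC[C@H](C)CCO[Si](C)(C)C(C)(C)C)C(C)(C)C[C@H](O[Si](C)(C)C(C)(C)C)C1 | intermediate
17 | (2S,9S,10R,13S)-2,15-bis[(tert-butyldimethylsilyl)oxy]labda-5,7-diene | CC1=CC=C2C(C)(C)C[C@H](O[Si](C)(C)C(C)(C)C)C[C@]2(C)[C@H]1CC[C@H](C)CCO[Si](C)(C)C(C)(C)C | intermediate
18 | (2S,5S,9S,10S,13S)-2,15-bis[(tert-butyldimethylsilyl)oxy]labd-7-ene | CC1=CC[C@H]2C(C)(C)C[C@H](O[Si](C)(C)C(C)(C)C)C[C@]2(C)[C@H]1CC[C@H](C)CCO[Si](C)(C)C(C)(C)C | intermediate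
19 | (2S,5S,9S,10S,13S)-2-[(tert-butyldimethylsilyl)oxy]labd-7-en-15-ol | CC1=CC[C@H]2C(C)(C)C[C@H](O[Si](C)(C)C(C)(C)C)C[C@]2(C)[C@H]1CC[C@H](C)CCO | intermediate
20 | [bis(2,2,2-trifluoroethoxy)phosphoryl]acetic acid | OC(=O)CP(=O)(OCC(F)(F)F)OCC(F)(F)F | starting material
21 | (2S,5S,9S,10S,13S)-2-[(tert-butyldimethylsilyl)oxy]labd-7-en-15-yl 2-[bis(2,2,2-trifluoroethoxy)phosphoryl]acetate | CC1=CC[C@H]2C(C)(C)C[C@H](O[Si](C)(C)C(C)(C)C)C[C@]2(C)[C@H]1CC[C@H](C)CCOC(=O)CP(=O)(OCC(F)(F)F)OCC(F)(F)F | intermediate
22 | 4-[(tert-butyldimethylsilyl)oxy]benzaldehyde | O=Cc1ccc(O[Si](C)(C)C(C)(C)C)cc1 | starting material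
23 | potassium salt of the phosphonate carbanion of 21 | [K+].CC1=CC[C@H]2C(C)(C)C[C@H](O[Si](C)(C)C(C)(C)C)C[C@]2(C)[C@H]1CC[C@H](C)CCOC(=O)[CH-]P(=O)(OCC(F)(F)F)OCC(F)(F)F | intermediate
24 | (2S,5S,9S,10S,13S)-2-[(tert-butyldimethylsilyl)oxy]labd-7-en-15-yl (2Z)-3-{4-[(tert-butyldimethylsilyl)oxy]phenyl}prop-2-enoate | CC1=CC[C@H]2C(C)(C)C[C@H](O[Si](C)(C)C(C)(C)C)C[C@]2(C)[C@H]1CC[C@H](C)CCOC(=O)/C=C\c1ccc(O[Si](C)(C)C(C)(C)C)cc1 | intermediate
25 | (2S,5S,9S,10S,13S)-2-hydroxylabd-7-en-15-yl (2Z)-3-(4-hydroxyphenyl)prop-2-enoate (CNP0301213.1) | CC1=CC[C@H]2C(C)(C)C[C@H](O)C[C@]2(C)[C@H]1CC[C@H](C)CCOC(=O)/C=C\c1ccc(O)cc1 | target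

**Step count**

Total: 16 steps. Longest linear sequence: 12 steps (steps 1–4 then 9–16, or equally steps 5–8 then 9–16).

**Steps most likely to fail**

1. Step 11 (key photocyclisation). What may go wrong: the two helical conformers of the triene are excited with little preference, so ring closure takes place on both faces of C10, and part of the material rests as open trienes in the photostationary state. Fallback: the stereochemistry is secured by a cycloreversion and reclosure loop in place of one selective pass. It sets out from triene 16 and comes back at diene 17. After irradiation the mixture is chromatographed and the (9β-H,10α-methyl) labda-5,7-diene F1, in which C20 is cis to the C2 oxygen, is irradiated on its own at 254 nm (quartz, ether, −40 °C), where the dienes absorb strongly. Conrotatory ring opening should return 16 together with its (6E,8E)-triene isomer F2. Renewed irradiation above 300 nm should convert F2 back into 16 and 16 into 17.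

2. Step 12 (mono-hydrogenation of the diene). What may go wrong: hydrogen is added across C7–C8 or 1,4 across C5 and C8 in place of C5–C6, or the reduction runs on to the saturated decalin. Fallback: dissolving-metal reduction in place of surface hydrogenation, setting out from 17 and coming back at 18. With Li in liquid NH3, THF and t-BuOH at −78 °C the diene radical anion should be protonated at C5 from the axial α direction and the resulting allyl anion at C6. This gives the trans-fused 7-ene, as known for steroidal 5,7-dienes, and an isolated trisubstituted alkene is not reduced further under these conditions. The silyl ethers are stable, and the fallback makes no new compound (F0).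

3. Step 10 (semi-hydrogenation). What may go wrong: the hindered alkyne is reduced too slowly or too far, and a long contact time lets the Z triene rearrange by [1,7]-hydrogen shift. Fallback: the Z alkene is brought in ready-made by cross-coupling, setting out from enyne 14 and triflate 6 and coming back at triene 16. Rhodium-catalysed trans-hydroboration of 14 (HBpin, [Rh(cod)Cl]2, P(i-Pr)3, Et3N, cyclohexane, 20 °C) should give the (1Z,3E)-dienyl pinacol boronate F3. Suzuki–Miyaura coupling of F3 with 6 (Pd(PPh3)4, aqueous TlOH, THF, 20 °C) proceeds with retention of alkene geometry and should give 16 without passing through dienyne 15.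

**Further compounds**

F1 | step 11 | (2S,9R,10S,13S)-2,15-bis[(tert-butyldimethylsilyl)oxy]labda-5,7-diene (9β-H, 10α-methyl diastereomer of 17) | CC1=CC=C2C(C)(C)C[C@H](O[Si](C)(C)C(C)(C)C)C[C@@]2(C)[C@@H]1CC[C@H](C)CCO[Si](C)(C)C(C)(C)C
F2 | step 11 | (2R,6E,8E,13S)-2,15-bis[(tert-butyldimethylsilyl)oxy]-9,10-secolabda-5(10),6,8-triene | CC1=C(/C=C/C(C)=C/CC[C@H](C)CCO[Si](C)(C)C(C)(C)C)C(C)(C)C[C@H](O[Si](C)(C)C(C)(C)C)C1
F0 | step 12 | none | none
F3 | step 10 | tert-butyl{[(3S,6E,8Z)-3,7-dimethyl-9-(4,4,5,5-tetramethyl-1,3,2-dioxaborolan-2-yl)nona-6,8-dien-1-yl]oxy}dimethylsilane | CC1(C)OB(/C=C\C(C)=C\CC[C@H](C)CCO[Si](C)(C)C(C)(C)C)OC1(C)C
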